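The route disconnects the 1,2-dioxane (O1–O2–C3–C4–C5–C6) at C5–C6. The quaternary peroxy carbon C6 is treated as the carbon of an ethyl dienyl ketone and ionised as a peroxycarbenium ion. C5 and the C4 ethyl branch are hidden in a trans-(trimethylsilylmethyl)cyclopropane on C3. In one operation, strain-releasing attack of the cyclopropane CH2 (C5) on C6 closes the ring, sets the C6 stereocentre, keeps C4 intact and unveils a C4 vinyl group that diimide later reduces chemoselectively. The precursor is an acyclic mixed peroxyketal, made by organocatalytic peroxy-Michael addition of the side-chain α-methoxy hydroperoxide to a cyclopropyl enal.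

Key step: step 13

Remark (assumption): ring atoms are numbered O1, O2, C3–C6 as in the target, the side chain C7–C14 from C6, and C4a is the cyclopropane carbon bearing CH2SiMe3; each chiral catalyst is assumed to follow its usual sense of induction, and its enantiomer would be used if it did not.

Step 1
Reactants: 1 (E)-pent-2-enal; 2 diethylzinc
Product: 3 (3R,4E)-hept-4-en-3-ol
Conditions: Et2Zn, (+)-3-exo-morpholinoisoborneol (4 mol %), hexane/toluene, 0 °C; aq NH4Cl
Reagents that add atoms: diethylzinc, CC[Zn]CC
Why: Amino-alcohol-catalysed enantioselective 1,2-addition of diethylzinc to an enal, in which the (+)-enantiomer of the ligand is chosen to deliver ethyl to the carbonyl face that gives the 3R carbinol.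

Step 2
Reactants: 3 (3R,4E)-hept-4-en-3-ol; 4 triethyl orthoacetate
Product: 5 ethyl (3R,4E)-3-ethylhept-4-enoate
Conditions: MeC(OEt)3 (excess), EtCO2H (cat), 140 °C, EtOH distilled off
Reagents that add atoms: triethyl orthoacetate, CCOC(C)(OCC)OCC
Why: Johnson–Claisen rearrangement through a chair transition state with the carbinol ethyl group equatorial transfers the C–O chirality suprafacially to the new C–C bond, setting the R configuration of the future C10 and the E alkene together.

Step 3
Reactants: 5 ethyl (3R,4E)-3-ethylhept-4-enoate; 6 dimethyl (1-diazo-2-oxopropyl)phosphonate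
Product: 8 (4R,5E)-4-ethyloct-5-en-1-yne, via aldehyde 7 (not isolated)
Conditions: i-Bu2AlH, CH2Cl2, −78 °C; then MeOH, K2CO3, 6, −78 °C to rt
Reagents that add atoms: dimethyl (1-diazo-2-oxopropyl)phosphonate, COP(=O)(OC)C(=[N+]=[N-])C(C)=O
Why: Half-reduction of the ester by i-Bu2AlH and Ohira–Bestmann (Seyferth–Gilbert) homologation of the aldehyde in the same flask give the terminal alkyne, and the stereocentre is β to the carbonyl group and so cannot epimerise.

Step 4
Reactants: 8 (4R,5E)-4-ethyloct-5-en-1-yne; 9 trimethylaluminium; 10 propanoyl chloride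
Product: 12 (4E,7R,8E)-7-ethyl-5-methylundeca-4,8-dien-3-one, via alkenylalane 11 (not isolated)
Conditions: Me3Al, Cp2ZrCl2 (20 mol %), CH2Cl2, 0 °C to rt; then EtCOCl, Pd(PPh3)4 (5 mol %), THF, 0 °C
Reagents that add atoms: trimethylaluminium, C[Al](C)C; propanoyl chloride, CCC(=O)Cl
Why: Zirconium-catalysed syn carboalumination (Negishi) places methyl on the internal and aluminium on the terminal alkyne carbon, and palladium-catalysed acylation of the alkenylalane with retention gives the E trisubstituted enone that carries C6 to C14 of the target.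

Step 5
Reactants: 12 (4E,7R,8E)-7-ethyl-5-methylundeca-4,8-dien-3-one; 13 methoxytrimethylsilane
Product: 14 (4E,7R,8E)-7-ethyl-3,3-dimethoxy-5-methylundeca-4,8-diene
Conditions: MeOSiMe3, Me3SiOTf (cat), CH2Cl2, −78 to −40 °C; pyridine quench
Reagents that add atoms: methoxytrimethylsilane, CO[Si](C)(C)C
Why: Ketalisation with MeOSiMe3 under catalytic Me3SiOTf (Noyori conditions) is aprotic and cold, so the conjugated ketone should be converted without migration or E/Z isomerisation of the trisubstituted alkene.

Step 6
Reactants: 14 (4E,7R,8E)-7-ethyl-3,3-dimethoxy-5-methylundeca-4,8-diene; 15 hydrogen peroxide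
Product: 16 (4E,7R,8E)-7-ethyl-3-hydroperoxy-3-methoxy-5-methylundeca-4,8-diene (both epimers at the ketal carbon)
Conditions: H2O2 (dried ethereal solution, excess), PPTS (cat), Et2O, 0 °C; NaHCO3 quench
Reagents that add atoms: hydrogen peroxide, OO
Why: Acid-catalysed exchange of one methoxy group of a ketal for hydrogen peroxide is the standard entry to α-alkoxy hydroperoxides, and mild acid at 0 °C should stop at the mono-hydroperoxide, whose ketal configuration is irrelevant because this carbon is ionised later.

Step 7
Reactants: 17 allyltrimethylsilane; 18 ethyl diazoacetate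
Product: 19 ethyl (1S,2S)-2-[(trimethylsilyl)methyl]cyclopropane-1-carboxylate
Conditions: [RuCl2(p-cymene)]2 (cat), 2,6-bis[(4R)-4-isopropyl-2-oxazolin-2-yl]pyridine, CH2Cl2, rt, slow addition of 18 to excess 17
Reagents that add atoms: ethyl diazoacetate, CCOC(=O)C=[N+]=[N-]
Why: Ruthenium–pybox-catalysed asymmetric cyclopropanation of a terminal alkene with a diazoacetate is trans-selective, and the ligand enantiomer is chosen so that the carbene adds to the alkene face giving the 1S,2S ester, which fixes the future C4 stereocentre.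

Step 8
Reactants: 19 ethyl (1S,2S)-2-[(trimethylsilyl)methyl]cyclopropane-1-carboxylate
Product: 20 (1S,2S)-2-[(trimethylsilyl)methyl]cyclopropane-1-carbaldehyde
Conditions: i-Bu2AlH, CH2Cl2, −78 °C; Rochelle salt work-up
Reagents that add atoms: none
Why: Low-temperature i-Bu2AlH reduction stops at the aluminium hemiacetal, which releases the aldehyde on work-up without touching either cyclopropane stereocentre.

Step 9
Reactants: 20 (1S,2S)-2-[(trimethylsilyl)methyl]cyclopropane-1-carbaldehyde; 21 (triphenylphosphoranylidene)acetaldehyde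
Product: 22 (2E)-3-{(1R,2S)-2-[(trimethylsilyl)methyl]cyclopropyl}prop-2-enal
Conditions: Ph3P=CHCHO, toluene, 80 °C
Reagents that add atoms: (triphenylphosphoranylidene)acetaldehyde, O=CC=P(c1ccccc1)(c1ccccc1)c1ccccc1
Why: Wittig olefination with the stabilised formylmethylene ylide gives the E enal selectively, and the neutral conditions spare the acid-sensitive cyclopropylmethylsilane (the descriptor at the ring carbon changes only through the priority rules).

Step 10
Reactants: 22 (2E)-3-{(1R,2S)-2-[(trimethylsilyl)methyl]cyclopropyl}prop-2-enal; 16 (4E,7R,8E)-7-ethyl-3-hydroperoxy-3-methoxy-5-methylundeca-4,8-diene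
Product: 23 (3R)-3-({(4E,7R,8E)-7-ethyl-3-methoxy-5-methylundeca-4,8-dien-3-yl}peroxy)-3-{(1S,2S)-2-[(trimethylsilyl)methyl]cyclopropyl}propanal (both epimers at the ketal carbon)
Conditions: (R)-2-[diphenyl(trimethylsilyloxy)methyl]pyrrolidine (20 mol %), PhCO2H (10 mol %), toluene, 0 °C
Reagents that add atoms: hydroperoxide 16, CCC(OC)(OO)/C=C(C)/C[C@@H](CC)/C=C/CC
Why: Iminium-catalysed asymmetric peroxy-Michael addition of an α-alkoxy hydroperoxide to an enal, in which the E iminium ion is attacked anti to the diphenyl(silyloxy)methyl group of the (R)-catalyst, should set C3 as R under catalyst control and deliver the mixed peroxyketal directly.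

Step 11
Reactants: 23 peroxy aldehyde; 24 sodium chlorite
Product: 25 (3R)-3-({(4E,7R,8E)-7-ethyl-3-methoxy-5-methylundeca-4,8-dien-3-yl}peroxy)-3-{(1S,2S)-2-[(trimethylsilyl)methyl]cyclopropyl}propanoic acid
Conditions: NaClO2, NaH2PO4, 2-methylbut-2-ene (large excess), t-BuOH/H2O, 0 °C
Reagents that add atoms: sodium chlorite, [Na+].[O-]Cl=O
Why: Pinnick oxidation converts the aldehyde into the acid under buffered conditions, the alkene scavenger takes up HOCl before it can reach the substrate alkenes, and neither the dialkyl peroxide nor the peroxyketal is oxidised.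

Step 12
Reactants: 25 peroxy acid; 26 (trimethylsilyl)diazomethane
Product: 27 methyl (3R)-3-({(4E,7R,8E)-7-ethyl-3-methoxy-5-methylundeca-4,8-dien-3-yl}peroxy)-3-{(1S,2S)-2-[(trimethylsilyl)methyl]cyclopropyl}propanoate
Conditions: Me3SiCHN2, toluene/MeOH, 0 °C
Reagents that add atoms: (trimethylsilyl)diazomethane, C[Si](C)(C)C=[N+]=[N-]
Why: Methylation of the acid with Me3SiCHN2 in methanol is neutral and fast, which masks the acid for the Lewis-acid step without exposing the peroxyketal or the β-peroxy carbonyl unit to acid or base.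

Step 13
Reactants: 27 methyl (3R)-3-({(4E,7R,8E)-7-ethyl-3-methoxy-5-methylundeca-4,8-dien-3-yl}peroxy)-3-{(1S,2S)-2-[(trimethylsilyl)methyl]cyclopropyl}propanoate
Product: 29 methyl 2-[(3R,4S,6R)-4-ethenyl-6-ethyl-6-[(1E,4R,5E)-4-ethyl-2-methylocta-1,5-dien-1-yl]-1,2-dioxan-3-yl]acetate, via peroxycarbenium triflate 28 (not isolated)
Conditions: Me3SiOTf, 2,6-di-tert-butyl-4-methylpyridine, CH2Cl2 (high dilution), −78 to −40 °C; Et3N quench
Reagents that add atoms: none
Why: Proposed new method: Me3SiOTf abstracts the methoxy group of 27 to give the allyl-conjugated peroxycarbenium ion 28, the cyclopropane CH2 (C5) attacks C6 as a σ-nucleophile while the C5–C4a bond breaks toward a β-silyl-stabilised cation, and loss of the silyl group leaves the C4 vinyl group, so ring strain and the silicon β-effect together drive C5–C6 bond formation. The closest known reactions are the Lewis-acid cyclisation of allylsilane-bearing monoperoxyketals to 1,2-dioxanes (an intramolecular Hosomi–Sakurai reaction of a peroxycarbenium ion) and the cyclopropylmethylsilane-terminated Prins cyclisation of oxocarbenium ions, and the untested part is the pairing of a cyclopropane σ-bond with a peroxycarbenium ion. The 1,2-dioxane closes through a six-membered chair in which both atoms of the C=O+ unit are endocyclic and the cleaved cyclopropane bond is exocyclic (6-exo with respect to the nucleophile). C6 is the only new stereocentre: allylic 1,3-strain from the C8 methyl group should hold the cation s-cis with O2 syn to the ethyl group, so that ethyl becomes axial and the dienyl chain equatorial, while backside attack at C5 keeps C4a equatorial and hence the cis-disposed C3 side chain axial, which corresponds to the 3R,4S,6R isomer with the C6 epimer as the expected by-product to be removed by chromatography; C3 and C4 are carried through unchanged because none of their bonds is broken. The step needs the cyclopropane to win over the 7,8- and 11,12-alkenes and the ester as nucleophile, which intramolecularity in a six-membered transition state and the β-silyl assistance should secure, and it needs the 7E geometry and the silane to survive, which low temperature and the hindered base (removing adventitious TfOH) should secure.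

Step 14
Reactants: 29 methyl 2-[(3R,4S,6R)-4-ethenyl-6-ethyl-6-[(1E,4R,5E)-4-ethyl-2-methylocta-1,5-dien-1-yl]-1,2-dioxan-3-yl]acetate
Product: 30 methyl 2-[(3R,4R,6R)-4,6-diethyl-6-[(1E,4R,5E)-4-ethyl-2-methylocta-1,5-dien-1-yl]-1,2-dioxan-3-yl]acetate
Conditions: KO2CN=NCO2K (portionwise), AcOH, MeOH, 0 °C to rt, stopped when the vinyl group is consumed
Reagents that add atoms: none
Why: Diimide reduction is a concerted hydrogen transfer that is highly sensitive to alkene substitution and leaves O–O bonds intact, so the monosubstituted vinyl group should be reduced well before the hindered E-disubstituted and trisubstituted side-chain alkenes (the change of the C4 descriptor from S to R is a priority effect only).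

Step 15
Reactants: 30 methyl 2-[(3R,4R,6R)-4,6-diethyl-6-[(1E,4R,5E)-4-ethyl-2-methylocta-1,5-dien-1-yl]-1,2-dioxan-3-yl]acetate; 31 lithium hydroxide
Product: 32 2-[(3R,4R,6R)-4,6-diethyl-6-[(1E,4R,5E)-4-ethyl-2-methylocta-1,5-dien-1-yl]-1,2-dioxan-3-yl]acetic acid
Conditions: LiOH, THF/H2O, 0 °C; then aq HCl to pH 3
Reagents that add atoms: lithium hydroxide, [Li+].[OH-]
Why: Saponification of the unhindered methyl ester by hydroxide at 0 °C should be faster than deprotonation at C2 and retro-peroxy-Michael ring opening, and the carboxylate once formed is protected against that pathway.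

Compound list
1 | (E)-pent-2-enal | CC/C=C/C=O | starting material
2 | diethylzinc | CC[Zn]CC | starting material
3 | (3R,4E)-hept-4-en-3-ol | CC[C@@H](O)/C=C/CC | intermediate
4 | triethyl orthoacetate | CCOC(C)(OCC)OCC | starting material
5 | ethyl (3R,4E)-3-ethylhept-4-enoate | CCOC(=O)C[C@@H](CC)/C=C/CC | intermediate
6 | dimethyl (1-diazo-2-oxopropyl)phosphonate | COP(=O)(OC)C(=[N+]=[N-])C(C)=O | starting material
7 | (3R,4E)-3-ethylhept-4-enal | O=CC[C@@H](CC)/C=C/CC | intermediate
8 | (4R,5E)-4-ethyloct-5-en-1-yne | C#CC[C@@H](CC)/C=C/CC | intermediate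
9 | trimethylaluminium | C[Al](C)C | starting material
10 | propanoyl chloride | CCC(=O)Cl | starting material
11 | [(1E,4R,5E)-4-ethyl-2-methylocta-1,5-dien-1-yl]dimethylalumane | C[Al](C)/C=C(C)/C[C@@H](CC)/C=C/CC | intermediate
12 | (4E,7R,8E)-7-ethyl-5-methylundeca-4,8-dien-3-one | CCC(=O)/C=C(C)/C[C@@H](CC)/C=C/CC | intermediate
13 | methoxytrimethylsilane | CO[Si](C)(C)C | starting material
14 | (4E,7R,8E)-7-ethyl-3,3-dimethoxy-5-methylundeca-4,8-diene | CCC(OC)(OC)/C=C(C)/C[C@@H](CC)/C=C/CC | intermediate
15 | hydrogen peroxide | OO | starting material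
16 | (4E,7R,8E)-7-ethyl-3-hydroperoxy-3-methoxy-5-methylundeca-4,8-diene (both epimers at C3) | CCC(OC)(OO)/C=C(C)/C[C@@H](CC)/C=C/CC | intermediate
17 | allyltrimethylsilane | C=CC[Si](C)(C)C | starting material
18 | ethyl diazoacetate | CCOC(=O)C=[N+]=[N-] | starting material
19 | ethyl (1S,2S)-2-[(trimethylsilyl)methyl]cyclopropane-1-carboxylate | CCOC(=O)[C@H]1C[C@@H]1C[Si](C)(C)C | intermediate
20 | (1S,2S)-2-[(trimethylsilyl)methyl]cyclopropane-1-carbaldehyde | O=C[C@H]1C[C@@H]1C[Si](C)(C)C | intermediate
21 | (triphenylphosphoranylidene)acetaldehyde | O=CC=P(c1ccccc1)(c1ccccc1)c1ccccc1 | starting material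
22 | (2E)-3-{(1R,2S)-2-[(trimethylsilyl)methyl]cyclopropyl}prop-2-enal | O=C/C=C/[C@H]1C[C@@H]1C[Si](C)(C)C | intermediate
23 | (3R)-3-({(4E,7R,8E)-7-ethyl-3-methoxy-5-methylundeca-4,8-dien-3-yl}peroxy)-3-{(1S,2S)-2-[(trimethylsilyl)methyl]cyclopropyl}propanal (both ketal epimers) | O=CC[C@@H](OOC(OC)(CC)/C=C(C)/C[C@@H](CC)/C=C/CC)[C@H]1C[C@@H]1C[Si](C)(C)C | intermediate
24 | sodium chlorite | [Na+].[O-]Cl=O | starting material
25 | (3R)-3-({(4E,7R,8E)-7-ethyl-3-methoxy-5-methylundeca-4,8-dien-3-yl}peroxy)-3-{(1S,2S)-2-[(trimethylsilyl)methyl]cyclopropyl}propanoic acid | OC(=O)C[C@@H](OOC(OC)(CC)/C=C(C)/C[C@@H](CC)/C=C/CC)[C@H]1C[C@@H]1C[Si](C)(C)C | intermediate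
26 | (trimethylsilyl)diazomethane | C[Si](C)(C)C=[N+]=[N-] | starting material
27 | methyl (3R)-3-({(4E,7R,8E)-7-ethyl-3-methoxy-5-methylundeca-4,8-dien-3-yl}peroxy)-3-{(1S,2S)-2-[(trimethylsilyl)methyl]cyclopropyl}propanoate | COC(=O)C[C@@H](OOC(OC)(CC)/C=C(C)/C[C@@H](CC)/C=C/CC)[C@H]1C[C@@H]1C[Si](C)(C)C | intermediate
28 | peroxycarbenium triflate derived from 27 by loss of methoxide | COC(=O)C[C@@H](O[O+]=C(CC)/C=C(C)/C[C@@H](CC)/C=C/CC)[C@H]1C[C@@H]1C[Si](C)(C)C.[O-]S(=O)(=O)C(F)(F)F | intermediate
29 | methyl 2-[(3R,4S,6R)-4-ethenyl-6-ethyl-6-[(1E,4R,5E)-4-ethyl-2-methylocta-1,5-dien-1-yl]-1,2-dioxan-3-yl]acetate | CC/C=C/[C@H](CC)C/C(C)=C/[C@@]1(CC)C[C@@H](C=C)[C@@H](CC(=O)OC)OO1 | intermediate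
30 | methyl 2-[(3R,4R,6R)-4,6-diethyl-6-[(1E,4R,5E)-4-ethyl-2-methylocta-1,5-dien-1-yl]-1,2-dioxan-3-yl]acetate | CC/C=C/[C@H](CC)C/C(C)=C/[C@@]1(CC)C[C@@H](CC)[C@@H](CC(=O)OC)OO1 | intermediate
31 | lithium hydroxide | [Li+].[OH-] | starting material
32 | 2-[(3R,4R,6R)-4,6-diethyl-6-[(1E,4R,5E)-4-ethyl-2-methylocta-1,5-dien-1-yl]-1,2-dioxan-3-yl]acetic acid | CC/C=C/[C@H](CC)C/C(C)=C/[C@@]1(CC)C[C@@H](CC)[C@@H](CC(=O)O)OO1 | target

Total step count: 15. Longest linear sequence: 12 steps (steps 1–6, then 10–15); the cyclopropane branch (steps 7–9) joins at step 10.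

Steps most likely to fail

Step 13. The cyclopropane may prove too weak a nucleophile for the stabilised cation, so that the ketal simply returns, the ring is opened by protodesilylation, or the cation reacts with a side-chain alkene. The fallback uses only established peroxycarbenium chemistry: both C–C bonds at the peroxide carbons are made with allylsilanes and their order is exchanged, so the ring is closed at C3–C4 instead. It sets out from ketal 14. Methyl 3-hydroperoxy-3-methoxypropanoate F1, made by ozonolysis of methyl but-3-enoate in MeOH/CH2Cl2 at −78 °C, is exchanged into 14 (PPTS, CH2Cl2, 0 °C) to give the bis-peroxyketal F2. Me3SiOTf-catalysed intermolecular Hosomi–Sakurai allylation with 17 at −78 °C should occur at the far more easily ionised ketone-derived centre and give the tertiary allyl peroxide F3 as both C6 epimers. Cross-metathesis of its terminal alkene with 17 (second-generation Hoveyda–Grubbs catalyst) gives the allylsilane F4. SnCl4 at −78 °C then ionises the remaining peroxyacetal, and 6-exo closure by the allylsilane forms the C3–C4 bond and the C4 vinyl group together. The route is rejoined at 29, which would have to be separated from its diastereomers because C6 is formed without control in this variant.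

Step 10. The bulky, acid-labile hydroperoxide 16 may add sluggishly, the enamine intermediate may attack the O–O bond and divert material to the epoxy aldehyde, or the allylic ketal may ionise under the acid co-catalyst. The same fallback applies if 16 cannot be secured cleanly in step 6. The peroxide is introduced with a small donor first and the ketone fragment afterwards. The fallback sets out from enal 22: with the same catalyst, 2-hydroperoxy-2-methoxypropane F5 (from ozonolysis of 2,3-dimethylbut-2-ene in MeOH) gives the peroxy aldehyde F6. Pinnick oxidation gives the acid F7 and Me3SiCHN2 gives the methyl ester F8. AcOH/THF/H2O removes the 2-methoxypropan-2-yl group to unmask the secondary hydroperoxide F9. PPTS-catalysed exchange of F9 into ketal 14 (CH2Cl2, molecular sieves) returns to the route at 27.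

Step 7. Catalyst-controlled cyclopropanation of the allylsilane may give insufficient trans/cis discrimination or enantiopurity, and this step fixes C4, which no later step can correct. The cyclopropane is then built by reagent-controlled Simmons–Smith chemistry on an allylic alcohol. The fallback sets out from 17: cross-metathesis with (Z)-but-2-ene-1,4-diol (second-generation Hoveyda–Grubbs catalyst) gives (2E)-4-(trimethylsilyl)but-2-en-1-ol F10. Charette cyclopropanation (Zn(CH2I)2 and the enantiomer of the tartaramide-derived dioxaborolane ligand that leads to the 1S,2S product) gives the cyclopropylmethanol F11. Dess–Martin oxidation returns to the route at aldehyde 20.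

Further compounds
F1 | step 13 | methyl 3-hydroperoxy-3-methoxypropanoate | COC(=O)CC(OC)OO
F2 | step 13 | methyl 3-({(4E,7R,8E)-7-ethyl-3-methoxy-5-methylundeca-4,8-dien-3-yl}peroxy)-3-methoxypropanoate | COC(=O)CC(OC)OOC(OC)(CC)/C=C(C)/C[C@@H](CC)/C=C/CC
F3 | step 13 | methyl 3-({(5E,8R,9E)-4,8-diethyl-6-methyldodeca-1,5,9-trien-4-yl}peroxy)-3-methoxypropanoate | COC(=O)CC(OC)OOC(CC)(CC=C)/C=C(C)/C[C@@H](CC)/C=C/CC
F4 | step 13 | methyl 3-({(6E,9R,10E)-5,9-diethyl-7-methyl-1-(trimethylsilyl)trideca-2,6,10-trien-5-yl}peroxy)-3-methoxypropanoate | COC(=O)CC(OC)OOC(CC)(CC=CC[Si](C)(C)C)/C=C(C)/C[C@@H](CC)/C=C/CC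
F5 | step 10 | 2-hydroperoxy-2-methoxypropane | COC(C)(C)OO
F6 | step 10 | (3R)-3-[(2-methoxypropan-2-yl)peroxy]-3-{(1S,2S)-2-[(trimethylsilyl)methyl]cyclopropyl}propanal | O=CC[C@@H](OOC(C)(C)OC)[C@H]1C[C@@H]1C[Si](C)(C)C
F7 | step 10 | (3R)-3-[(2-methoxypropan-2-yl)peroxy]-3-{(1S,2S)-2-[(trimethylsilyl)methyl]cyclopropyl}propanoic acid | OC(=O)C[C@@H](OOC(C)(C)OC)[C@H]1C[C@@H]1C[Si](C)(C)C
F8 | step 10 | methyl (3R)-3-[(2-methoxypropan-2-yl)peroxy]-3-{(1S,2S)-2-[(trimethylsilyl)methyl]cyclopropyl}propanoate | COC(=O)C[C@@H](OOC(C)(C)OC)[C@H]1C[C@@H]1C[Si](C)(C)C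
F9 | step 10 | methyl (3R)-3-hydroperoxy-3-{(1S,2S)-2-[(trimethylsilyl)methyl]cyclopropyl}propanoate | COC(=O)C[C@@H](OO)[C@H]1C[C@@H]1C[Si](C)(C)C
F10 | step 7 | (2E)-4-(trimethylsilyl)but-2-en-1-ol | C[Si](C)(C)C/C=C/CO
F11 | step 7 | {(1S,2S)-2-[(trimethylsilyl)methyl]cyclopropyl}methanol | OC[C@H]1C[C@@H]1C[Si](C)(C)C
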